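## The problem

Guanipiperazine A (26) is a 14-membered meta,para-cyclophane. Ring A is a phenol whose hydroxyl (C4) is flanked by the guanin-8-yl group (C5) and the ether oxygen (C3); ring B is a para-phenylene; the two are joined by the diaryl ether oxygen on one side and, through two benzylic methylenes, by C2 and C5 of a piperazine on the other. The ring bends the para-phenylene, so closing the macrocycle is the hard part, and a direct aryl ether coupling on an open chain must overcome both strain and oligomerisation. The only stereocentres are C2 and C5 of the piperazine, both S; they lie 1,4 to each other, neither can direct the other, and both are α-carbons of L-arylalanines, so they are best bought and then only guarded against epimerisation while they are α to a carbonyl. The guanine is insoluble, metal-binding and rich in N–H bonds and must come last; the two secondary amines must be masked during acylation and nickel catalysis; the electron-rich phenol is sensitive to oxidants. C5 of ring A is the only free position ortho to the phenol, so a late ortho-functionalisation is regiochemically unambiguous. The key step rests on the fact that the ether oxygen joins C3 of ring A to C4' of ring B, the carbon para to the benzylic methylene: an aryl benzoate, ring A–O–C(=O)–C4', has the same connectivity plus one carbonyl carbon, so a 15-membered lactone closed by ordinary acylation can become the ether ring by loss of CO.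

## Retrosynthesis

**Guanine.** Removing the Boc groups of 25 gives 26, and cutting C8–N7 and C8–N9 of 25 leads to salicylaldehyde 21 and 2,5,6-triaminopyrimidin-4(3H)-one 22. The neighbouring cut, the C8–aryl bond by cross-coupling, would need a soluble protected 8-haloguanine and an ortho-metalated phenol next to a strained ether. The annulation instead brings the whole heterocycle in one operation from a commercial pyrimidine. The forward reaction must condense at the 5-amino group, close onto the 6-amino group and be oxidised without harming the phenol; the nitrogens carry Boc so that the last step is acid only.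

**Formyl group.** The bond between C5 of ring A and the formyl carbon of 21 is cut to give N,N'-di-Boc-piperazinomycin 20. C5 is the only free ortho position of the phenol and ring B is not a phenol, so a phenoxide-directed formylation has one site to choose.

**Protecting groups.** Boc does not survive BBr3, and carbamates are a needless liability at 150 °C under nickel. 20 is therefore derived from N,N'-dibenzylpiperazinomycin 18 by hydrogenolysis with in situ Boc capture, and 18 from the methyl ether 17. Tertiary benzylamines and an aryl methyl ether offer the catalyst no acyl C–O, N–H or O–H bond.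

**Key disconnection.** The C4'–O bond of 17 is cut by formally inserting CO, which gives the 15-membered aryl ester 16. A direct Ullmann, SNAr or Chan–Lam closure would have to form the strained ring from an open chain; here the two atoms are already tethered and the bond forms at one metal centre. The precursor is no simpler in atom count, but its ring is one atom larger, contains a planar ester and is reachable by acylation. The forward reaction needs nickel insertion at C(acyl)–O, CO loss and C–O reductive elimination.

**Lactone.** The O–C(acyl) bond of 16 is cut to the hydroxy acid 15. The cis relation of the two benzyl arms on the piperazine lets the ring A phenol reach the para carboxyl of ring B. A carbodiimide activation that touches only the acid is required.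

**Carboxyl and phenol.** The C4'–CO2H bond of 15 is traced to an aryl bromide and the ring A C3–OH bond to an aryl iodide, via 13 and 10. Both halides are inert to borane, and they are told apart by the rate of halogen–metal exchange. Bromophenol 13 is also the substrate for a conventional copper-mediated ether closure, which insures the route.

**Piperazine.** The N-benzyl bonds of 10 are cut to give 9, and the two ring methylenes of 9 are traced to the lactam carbonyls of diketopiperazine 7. Reducing before benzylating avoids base on the epimerisable diketopiperazine.

**Amide bonds.** 7 opens to dipeptide 5, which comes from 4 by O-methylation, and 4 from methyl 3-iodo-L-tyrosinate hydrochloride 2 and N-Boc-4-bromo-L-phenylalanine 3; 2 comes from 3-iodo-L-tyrosine 1. A bromophenylalanine is preferred to tyrosine for ring B: a tyrosine phenol would compete in N-benzylation and would need a triflate that palladium cannot address before the more reactive ring A iodide.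

## Roads not taken

**Alternative 1:** The strategic cut is C8–N7 and C8–N9 of the guanine. The ring A salicylaldehyde A1 (identical with 21) is condensed with pyrimidine 22 and the aminal is oxidised in air with Na2S2O5 in hot DMF to give N,N'-di-Boc-guanipiperazine A, A2 (identical with 25).
- Merits: convergent, the polar heterocycle is attached last, the regiochemistry is unambiguous, and the reaction class is known.
- Weak points: it is silent on the real difficulty, the 14-membered ring, which would have to come from a conventional copper-mediated ether closure on an open chain. The annulation also runs on a hindered, electron-rich aldehyde with a poorly soluble, air-sensitive triamine.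
- Comparison: the chosen plan uses this same annulation as step 14, so the two differ only in how the macrocycle is closed. With an Ullmann closure from 13, Alternative 1 would be two steps shorter and would use only precedented steps. The chosen plan sets against this a unimolecular ring contraction driven by gas loss, and it keeps the Ullmann closure available from 13.

**Alternative 2:** The cut is the diaryl ether C–O bond between the ring B phenol oxygen and the ring A ortho carbon. The tetrabromo bisphenol A3 has two identical dibromophenol rings and derives from one amino acid used twice. It is oxidised at an anode in methanol with LiClO4, and the dienone is reduced with Zn in acetic acid to give N,N'-di-Boc-tribromopiperazinomycin A4.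
- Merits: biomimetic; the two rings need not be differentiated; and A4 would reach 20 after hydrogenolysis of three C–Br bonds in about half the steps the chosen plan needs.
- Weak points: the strained ring closes at a cationic intermediate under no catalyst control, where methanol capture, C–C coupling and oligomerisation compete. The bromines that steer the coupling are dead weight. The one bromine on ring A marks the carbon that must carry C8, but it cannot be kept selectively while the two on ring B are removed.
- Comparison: Alternative 2 is clearly shorter to the macrocycle. The chosen plan offers in return a closure under defined catalytic control, no halogen baggage and no electrolysis at high dilution.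

**Alternative 3:** The cuts are N1–C6 and N4–C3 of the piperazine. The bis-Cbz bis-aldehyde A5 is an isodityrosine-type bis(amino aldehyde) with the diaryl ether already in place. It is hydrogenolysed over Pd/C at high dilution; the freed amines condense head-to-tail with the aldehydes and the bis-imine is reduced in the same pot to piperazinomycin A6 (identical with 19).
- Merits: the ether is made intermolecularly where it is easy, both rings close in one operation, and protecting groups are few. If it worked it would be the shortest route to the core.
- Weak points: α-amino aldehydes are configurationally labile. The intermediate 2,5-dihydropyrazine has its stereocentres α to C=N, can tautomerise to the enamine or aromatise to a pyrazine, and either path erases both stereocentres. Aldehyde reduction and intermolecular condensation also compete with the strained double closure.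
- Comparison: Alternative 3 wins on step economy. The chosen plan keeps both stereocentres as amine-flanked sp3 carbons with no acidic hydrogen from step 5 onward and closes each ring separately.

Key step: step 10

Assumption: 2,5,6-triaminopyrimidin-4(3H)-one (22) is used as the free base, liberated from its commercial sulfate immediately before step 14, because the free base oxidises on storage in air.

## Route

Step 1
Reactants: 1 3-iodo-L-tyrosine
Product: 2 methyl 3-iodo-L-tyrosinate hydrochloride
Conditions: SOCl2, MeOH, 0 °C → reflux
Reagents that add atoms: methanol, CO; thionyl chloride, O=S(Cl)Cl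
Why: Fischer esterification with HCl generated from SOCl2 and methanol; the same HCl supplies the chloride of the ammonium salt, which protects the amine, and the stereocentre is not touched.

Step 2
Reactants: 2 methyl 3-iodo-L-tyrosinate hydrochloride; 3 N-Boc-4-bromo-L-phenylalanine
Product: 4 methyl N-(N-Boc-4-bromo-L-phenylalanyl)-3-iodo-L-tyrosinate
Conditions: EDC·HCl, HOBt, iPr2NEt, CH2Cl2–DMF, 0 °C → rt
Reagents that add atoms: none
Why: Carbodiimide/HOBt amide coupling of a urethane-protected amino acid, which does not racemise through an oxazolone; the amine outcompetes the free iodophenol for the active ester.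

Step 3
Reactants: 4 methyl N-(N-Boc-4-bromo-L-phenylalanyl)-3-iodo-L-tyrosinate
Product: 5 methyl N-(N-Boc-4-bromo-L-phenylalanyl)-3-iodo-O-methyl-L-tyrosinate
Conditions: CH3I, K2CO3, DMF, rt
Reagents that add atoms: iodomethane, CI
Why: Williamson etherification of the only acidic OH, the ortho-iodophenol; K2CO3 at room temperature should neither alkylate the carbamate or amide N–H nor epimerise the α-carbons.

Step 4
Reactants: 5 methyl N-(N-Boc-4-bromo-L-phenylalanyl)-3-iodo-O-methyl-L-tyrosinate
Product: 7 (3S,6S)-3-(4-bromobenzyl)-6-(3-iodo-4-methoxybenzyl)piperazine-2,5-dione, via dipeptide amine formate 6 (not isolated)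
Conditions: HCO2H, rt; evaporate; sec-BuOH–toluene (4:1), reflux
Reagents that add atoms: none
Why: Acidolysis of the Boc group, then thermal cyclisation of the dipeptide ester by 6-exo-trig aminolysis to the diketopiperazine; the weakly acidic medium should avoid epimerisation, so the cis (3S,6S) ring is expected.

Step 5
Reactants: 7 (3S,6S)-3-(4-bromobenzyl)-6-(3-iodo-4-methoxybenzyl)piperazine-2,5-dione
Product: 9 (2S,5S)-2-(4-bromobenzyl)-5-(3-iodo-4-methoxybenzyl)piperazine, via bis(amine–borane) adduct 8 (not isolated)
Conditions: BH3·THF, THF, reflux; then MeOH, HCl, reflux; NaOH work-up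
Reagents that add atoms: none
Why: Borane reduction of both secondary lactams, which leaves aryl iodide, aryl bromide and aryl methyl ether untouched and cannot epimerise the α-carbons; acidic methanolysis cleaves the amine–borane adduct.

Step 6
Reactants: 9 (2S,5S)-2-(4-bromobenzyl)-5-(3-iodo-4-methoxybenzyl)piperazine
Product: 10 (2S,5S)-1,4-dibenzyl-2-(4-bromobenzyl)-5-(3-iodo-4-methoxybenzyl)piperazine
Conditions: BnBr, K2CO3, MeCN, 70 °C
Reagents that add atoms: benzyl bromide, BrCc1ccccc1
Why: Double SN2 N-alkylation of the two secondary amines; with no phenol present there is no O-alkylation, and the α-branch at each nitrogen slows quaternisation.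

Step 7
Reactants: 10 (2S,5S)-1,4-dibenzyl-2-(4-bromobenzyl)-5-(3-iodo-4-methoxybenzyl)piperazine
Product: 13 5-{[(2S,5S)-1,4-dibenzyl-5-(4-bromobenzyl)piperazin-2-yl]methyl}-2-methoxyphenol, via arylmagnesium chloride 11 (not isolated), via dimethyl arylboronate 12 (not isolated)
Conditions: iPrMgCl·LiCl, THF, −15 → 0 °C; B(OMe)3, −15 °C → rt; AcOH, 30% aq. H2O2, 0 °C → rt
Reagents that add atoms: hydrogen peroxide, OO
Why: Iodine–magnesium exchange is much faster than bromine–magnesium exchange and is assisted by the ortho methoxy group, so only ring A is metalated; borylation and peroxide oxidation (1,2-aryl shift from boron to oxygen) in acetic acid, where both amines are protonated and shielded from N-oxidation, should give the phenol.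

Step 8
Reactants: 13 5-{[(2S,5S)-1,4-dibenzyl-5-(4-bromobenzyl)piperazin-2-yl]methyl}-2-methoxyphenol
Product: 15 4-{[(2S,5S)-1,4-dibenzyl-5-(3-hydroxy-4-methoxybenzyl)piperazin-2-yl]methyl}benzoic acid, via dilithio species 14 (not isolated)
Conditions: n-BuLi (2.2 equiv), THF, −78 °C; CO2, −78 °C → rt; aq. HCl to pH 6
Reagents that add atoms: carbon dioxide, O=C=O
Why: The first equivalent of n-BuLi deprotonates the phenol, the second effects bromine–lithium exchange, and the aryllithium is carboxylated by CO2; the lithium phenoxide does not undergo Kolbe–Schmitt carboxylation at this temperature.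

Step 9
Reactants: 15 4-{[(2S,5S)-1,4-dibenzyl-5-(3-hydroxy-4-methoxybenzyl)piperazin-2-yl]methyl}benzoic acid
Product: 16 15-membered macrolactone (N,N'-dibenzyl, O-methyl; ring A C3 aryl ester of the ring B C4' carboxylic acid)
Conditions: DCC, DMAP, DMAP·HCl, CHCl3, reflux, syringe-pump addition (final 1 mM)
Reagents that add atoms: none
Why: Keck–Boden macrolactonisation: only the carboxyl group is activated, the acylpyridinium is captured by the phenol under high dilution, and DMAP·HCl suppresses N-acylurea formation; the cis 2,5-arms of the piperazine place the phenol within reach of the para carboxyl group.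

Step 10
Reactants: 16 15-membered macrolactone (N,N'-dibenzyl, O-methyl)
Product: 17 N,N'-dibenzyl-O-methylpiperazinomycin
Conditions: Ni(cod)2 (20 mol %), 3,4-bis(dicyclohexylphosphino)thiophene (dcypt, 40 mol %), K3PO4, toluene (5 mM), 150 °C, sealed tube
Reagents that add atoms: none
Why: Proposed new method: zerovalent nickel bound to the electron-rich cis-chelating bisphosphine should add oxidatively to the C(acyl)–O bond of the aryl ester to give a 16-membered aroyl aryloxide complex of divalent nickel, lose CO by aryl migration and dissociation, and form the ether by C–O reductive elimination from the resulting 15-membered arylnickel aryloxide; the closest known reaction type is the nickel- or palladium-catalysed decarbonylative etherification of acyclic aryl arenecarboxylates, best developed for azinecarboxylates. The 14-membered ring is closed not by an end-to-end cyclisation but by ring contraction (15 → 14) through reductive elimination within the coordination sphere of one metal atom, the two reacting atoms having been tethered beforehand by the ester. No stereocentre is formed, and the two S centres carry no acidic hydrogen and cannot epimerise under K3PO4. The step needs insertion at C(acyl)–O and not at C(aryl)–O, which the chelating dialkylphosphine and the electron-rich, methoxy-flanked ring A carbon should secure. It also needs reductive elimination to outrun protodemetalation and intermolecular aryloxide exchange, which the electron-rich guaiacol-type aryloxide, the cis geometry enforced by the ligand, the dilute solution and the irreversible escape of CO all favour. The tertiary benzylamines and the methyl ether offer the catalyst no competing acyl C–O, N–H or O–H bond. A benzoate lacking the ring nitrogen of the best known substrates is expected to react more slowly, which is why temperature and catalyst loading are high.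

Step 11
Reactants: 17 N,N'-dibenzyl-O-methylpiperazinomycin
Product: 18 N,N'-dibenzylpiperazinomycin
Conditions: BBr3 (excess), CH2Cl2, −78 → 0 °C; then H2O
Reagents that add atoms: none
Why: Lewis acid cleavage of the aryl methyl ether; the diaryl ether has no alkyl C–O bond to cleave and the benzylamines only bind the reagent, which is therefore used in excess.

Step 12
Reactants: 18 N,N'-dibenzylpiperazinomycin
Product: 20 N,N'-di-Boc-piperazinomycin, via piperazinomycin 19 (not isolated)
Conditions: H2 (4 atm), Pd(OH)2/C, Boc2O, MeOH–EtOAc, rt
Reagents that add atoms: di-tert-butyl dicarbonate, CC(C)(C)OC(=O)OC(=O)OC(C)(C)C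
Why: Hydrogenolysis of both N-benzyl groups with in situ carbamoylation of the freed secondary amines, which prevents catalyst inhibition by the diamine; the diaryl ether and the homobenzylic ring C–N bonds are not hydrogenolysed, and the hindered phenol is not acylated without an acylation catalyst.

Step 13
Reactants: 20 N,N'-di-Boc-piperazinomycin
Product: 21 N,N'-di-Boc-5-formylpiperazinomycin (formyl on ring A ortho to the phenol)
Conditions: MgCl2, Et3N, (CH2O)n, MeCN, reflux
Reagents that add atoms: paraformaldehyde (as formaldehyde), C=O
Why: Magnesium-mediated ortho-formylation of phenols (Casnati–Skattebøl): the magnesium phenoxide delivers formaldehyde to the ortho carbon and a second formaldehyde oxidises the benzylic alkoxide to the aldehyde; the only free ortho position is the one needed and ring B, not being a phenol, is inert.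

Step 14
Reactants: 21 N,N'-di-Boc-5-formylpiperazinomycin; 22 2,5,6-triaminopyrimidin-4(3H)-one
Product: 25 N,N'-di-Boc-guanipiperazine A, via Schiff base 23 (not isolated), via 7,8-dihydroguanine 24 (not isolated)
Conditions: Na2S2O5, DMF, 110 °C, open to air
Reagents that add atoms: none
Why: Traube-type oxidative imidazole annulation: the 5-amino group, the only one not deactivated by amidine or vinylogous amide conjugation, forms the Schiff base, the 6-amino group adds to give the aminal, and air oxidation aromatises it to the 8-arylguanine; Na2S2O5 delivers the aldehyde as its bisulfite adduct.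

Step 15
Reactants: 25 N,N'-di-Boc-guanipiperazine A
Product: 26 guanipiperazine A
Conditions: TFA–CH2Cl2 (1:1), 0 °C → rt; basic ion-exchange work-up to the free base
Reagents that add atoms: none
Why: Acidolytic removal of both Boc groups; guanine, phenol and diaryl ether are stable to TFA, and no stereocentre is at risk.

## Compound list

1 | 3-iodo-L-tyrosine | N[C@@H](Cc1ccc(O)c(I)c1)C(=O)O | starting material
2 | methyl 3-iodo-L-tyrosinate hydrochloride | Cl.N[C@@H](Cc1ccc(O)c(I)c1)C(=O)OC | intermediate
3 | N-Boc-4-bromo-L-phenylalanine | CC(C)(C)OC(=O)N[C@@H](Cc1ccc(Br)cc1)C(=O)O | starting material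
4 | methyl N-(N-Boc-4-bromo-L-phenylalanyl)-3-iodo-L-tyrosinate | CC(C)(C)OC(=O)N[C@@H](Cc1ccc(Br)cc1)C(=O)N[C@@H](Cc1ccc(O)c(I)c1)C(=O)OC | intermediate
5 | methyl N-(N-Boc-4-bromo-L-phenylalanyl)-3-iodo-O-methyl-L-tyrosinate | CC(C)(C)OC(=O)N[C@@H](Cc1ccc(Br)cc1)C(=O)N[C@@H](Cc1ccc(OC)c(I)c1)C(=O)OC | intermediate
6 | methyl N-(4-bromo-L-phenylalanyl)-3-iodo-O-methyl-L-tyrosinate formate salt | N[C@@H](Cc1ccc(Br)cc1)C(=O)N[C@@H](Cc1ccc(OC)c(I)c1)C(=O)OC.OC=O | intermediate (not isolated)
7 | (3S,6S)-3-(4-bromobenzyl)-6-(3-iodo-4-methoxybenzyl)piperazine-2,5-dione | Brc1ccc(cc1)C[C@H]1C(=O)N[C@H](C(=O)N1)Cc1ccc(OC)c(I)c1 | intermediate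
8 | bis(amine–borane) adduct of piperazine 9 | Brc1ccc(cc1)C[C@H]1C[NH+]([BH3-])[C@H](C[NH+]1[BH3-])Cc1ccc(OC)c(I)c1 | intermediate (not isolated)
9 | (2S,5S)-2-(4-bromobenzyl)-5-(3-iodo-4-methoxybenzyl)piperazine | Brc1ccc(cc1)C[C@H]1CN[C@H](CN1)Cc1ccc(OC)c(I)c1 | intermediate
10 | (2S,5S)-1,4-dibenzyl-2-(4-bromobenzyl)-5-(3-iodo-4-methoxybenzyl)piperazine | Brc1ccc(cc1)C[C@H]1CN(Cc2ccccc2)[C@H](CN1Cc1ccccc1)Cc1ccc(OC)c(I)c1 | intermediate
11 | arylmagnesium chloride of 10 (MgCl in place of iodine) | Brc1ccc(cc1)C[C@H]1CN(Cc2ccccc2)[C@H](CN1Cc1ccccc1)Cc1ccc(OC)c([Mg]Cl)c1 | intermediate (not isolated)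
12 | dimethyl arylboronate of 10 (B(OMe)2 in place of iodine) | Brc1ccc(cc1)C[C@H]1CN(Cc2ccccc2)[C@H](CN1Cc1ccccc1)Cc1ccc(OC)c(B(OC)OC)c1 | intermediate (not isolated)
13 | 5-{[(2S,5S)-1,4-dibenzyl-5-(4-bromobenzyl)piperazin-2-yl]methyl}-2-methoxyphenol | Brc1ccc(cc1)C[C@H]1CN(Cc2ccccc2)[C@H](CN1Cc1ccccc1)Cc1ccc(OC)c(O)c1 | intermediate
14 | dilithio species (lithium phenoxide, ring B aryllithium) | [Li]c1ccc(cc1)C[C@H]1CN(Cc2ccccc2)[C@H](CN1Cc1ccccc1)Cc1ccc(OC)c(O[Li])c1 | intermediate (not isolated)
15 | 4-{[(2S,5S)-1,4-dibenzyl-5-(3-hydroxy-4-methoxybenzyl)piperazin-2-yl]methyl}benzoic acid | OC(=O)c1ccc(cc1)C[C@H]1CN(Cc2ccccc2)[C@H](CN1Cc1ccccc1)Cc1ccc(OC)c(O)c1 | intermediate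
16 | 15-membered macrolactone, N,N'-dibenzyl, O-methyl | COc1ccc2cc1OC(=O)c1ccc(cc1)C[C@H]1CN(Cc3ccccc3)[C@H](CN1Cc1ccccc1)C2 | intermediate
17 | N,N'-dibenzyl-O-methylpiperazinomycin | COc1ccc2cc1Oc1ccc(cc1)C[C@H]1CN(Cc3ccccc3)[C@H](CN1Cc1ccccc1)C2 | intermediate
18 | N,N'-dibenzylpiperazinomycin | Oc1ccc2cc1Oc1ccc(cc1)C[C@H]1CN(Cc3ccccc3)[C@H](CN1Cc1ccccc1)C2 | intermediate
19 | piperazinomycin | Oc1ccc2cc1Oc1ccc(cc1)C[C@H]1CN[C@H](CN1)C2 | intermediate (not isolated)
20 | N,N'-di-Boc-piperazinomycin | Oc1ccc2cc1Oc1ccc(cc1)C[C@H]1CN(C(=O)OC(C)(C)C)[C@H](CN1C(=O)OC(C)(C)C)C2 | intermediate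
21 | N,N'-di-Boc-5-formylpiperazinomycin | O=Cc1cc2cc(c1O)Oc1ccc(cc1)C[C@H]1CN(C(=O)OC(C)(C)C)[C@H](CN1C(=O)OC(C)(C)C)C2 | intermediate
22 | 2,5,6-triaminopyrimidin-4(3H)-one | Nc1nc(N)c(N)c(=O)[nH]1 | starting material
23 | Schiff base of 21 with the 5-amino group of 22 | Nc1nc(N)c(N=Cc2cc3cc(c2O)Oc2ccc(cc2)C[C@H]2CN(C(=O)OC(C)(C)C)[C@H](CN2C(=O)OC(C)(C)C)C3)c(=O)[nH]1 | intermediate (not isolated)
24 | 8-aryl-7,8-dihydroguanine (C8 configuration undefined) | Nc1nc2NC(c3cc4cc(c3O)Oc3ccc(cc3)C[C@H]3CN(C(=O)OC(C)(C)C)[C@H](CN3C(=O)OC(C)(C)C)C4)Nc2c(=O)[nH]1 | intermediate (not isolated)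
25 | N,N'-di-Boc-guanipiperazine A | Nc1nc2nc(-c3cc4cc(c3O)Oc3ccc(cc3)C[C@H]3CN(C(=O)OC(C)(C)C)[C@H](CN3C(=O)OC(C)(C)C)C4)[nH]c2c(=O)[nH]1 | intermediate
26 | guanipiperazine A | Nc1nc2nc(-c3cc4cc(c3O)Oc3ccc(cc3)C[C@H]3CN[C@H](CN3)C4)[nH]c2c(=O)[nH]1 | target

## Step count and risk

Total steps: 15. Longest linear sequence: 15 steps (1 → 26); 3 and 22 are used as purchased.

**Step 10 (key step, new method).** The most likely failure is slow C–O reductive elimination from the arylnickel aryloxide, because ring B is an electron-neutral aryl group and not an azine. The intermediate would then be lost by protodemetalation or by intermolecular aryloxide exchange to oligomers, or the liberated CO would tie up the zerovalent nickel. The fallback uses known chemistry and sets out from bromophenol 13, which already has the phenol on ring A and a halide at C4' of ring B. An intramolecular Ullmann etherification (CuCl, 2,2,6,6-tetramethylheptane-3,5-dione, Cs2CO3, NMP, 120 °C, high dilution), a reaction type with precedent for 14-membered meta,para-bridged diaryl ethers, closes the ring and returns to the route at 17. Steps 8 and 9 are then bypassed and no new compound is made (F0).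

**Step 9.** Intermolecular esterification to oligomers, or rearrangement of the O-acylisourea to the N-acylurea, may outrun ring closure if the seco acid does not readily fold. The fallback sets out from 13 and closes the lactone by palladium-catalysed carbonylative macrolactonisation (Pd(OAc)2, Xantphos, CO (1 atm), Et3N, toluene, 90 °C, slow addition). Oxidative addition to the C–Br bond, CO insertion and capture of the aroylpalladium by the tethered phenoxide return to the route at 16; no new compound is made (F0).

**Step 7.** Incomplete exchange on the electron-rich ring, protonation of the aryl Grignard to the reduced arene, or N-oxidation in the peroxide stage are the likely losses. The fallback sets out from 10 and differentiates the halides by their rate of oxidative addition. Miyaura borylation (Pd(dppf)Cl2, B2pin2, KOAc, DMSO, 70 °C) should give the ring A pinacol boronate F1, and oxidation with NaBO3·4H2O in THF–water returns to the route at 13.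

**Step 8.** Poor solubility of the lithium phenoxide may stall the exchange, the aryllithium may be protonated or butylated, and the zwitterionic product may be hard to isolate. The fallback sets out from 13. Palladium-catalysed methoxycarbonylation (Pd(OAc)2, Xantphos, CO (1 atm), Et3N, MeOH, 70 °C) should give the ring B methyl ester F2, and saponification with LiOH in THF–water returns to the route at 15.

**Step 14.** The triamine may be oxidised before it condenses, the aminal may fail to aromatise, or the carbamates may be partly lost at 110 °C. The fallback sets out from 21 and replaces the oxidative closure by the acylation–cyclodehydration form of the Traube synthesis. Pinnick oxidation (NaClO2, NaH2PO4, 2-methyl-2-butene, t-BuOH–water) should give the ring A salicylic acid F3. Amide coupling with 22 at its 5-amino group (EDC·HCl, HOBt, DMF) should give the 5-aroylamino-2,6-diaminopyrimidinone F4. Cyclodehydration in hot aqueous NaOH, to which the Boc groups are stable, returns to the route at 25.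

## Further compounds

F0 | step 10 | none | none
F0 | step 9 | none | none
F1 | step 7 | ring A pinacol boronate of 10 (Bpin in place of iodine) | Brc1ccc(cc1)C[C@H]1CN(Cc2ccccc2)[C@H](CN1Cc1ccccc1)Cc1ccc(OC)c(B2OC(C)(C)C(C)(C)O2)c1
F2 | step 8 | methyl 4-{[(2S,5S)-1,4-dibenzyl-5-(3-hydroxy-4-methoxybenzyl)piperazin-2-yl]methyl}benzoate | COC(=O)c1ccc(cc1)C[C@H]1CN(Cc2ccccc2)[C@H](CN1Cc1ccccc1)Cc1ccc(OC)c(O)c1
F3 | step 14 | N,N'-di-Boc-piperazinomycin-5-carboxylic acid (ring A salicylic acid) | OC(=O)c1cc2cc(c1O)Oc1ccc(cc1)C[C@H]1CN(C(=O)OC(C)(C)C)[C@H](CN1C(=O)OC(C)(C)C)C2
F4 | step 14 | 5-aroylamino-2,6-diaminopyrimidin-4(3H)-one from F3 and 22 | Nc1nc(N)c(NC(=O)c2cc3cc(c2O)Oc2ccc(cc2)C[C@H]2CN(C(=O)OC(C)(C)C)[C@H](CN2C(=O)OC(C)(C)C)C3)c(=O)[nH]1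
A1 | alternative 1 | N,N'-di-Boc-5-formylpiperazinomycin | O=Cc1cc2cc(c1O)Oc1ccc(cc1)C[C@H]1CN(C(=O)OC(C)(C)C)[C@H](CN1C(=O)OC(C)(C)C)C2
A2 | alternative 1 | N,N'-di-Boc-guanipiperazine A | Nc1nc2nc(-c3cc4cc(c3O)Oc3ccc(cc3)C[C@H]3CN(C(=O)OC(C)(C)C)[C@H](CN3C(=O)OC(C)(C)C)C4)[nH]c2c(=O)[nH]1
A3 | alternative 2 | di-tert-butyl (2S,5S)-2,5-bis(3,5-dibromo-4-hydroxybenzyl)piperazine-1,4-dicarboxylate | Oc1c(Br)cc(cc1Br)C[C@H]1CN(C(=O)OC(C)(C)C)[C@H](CN1C(=O)OC(C)(C)C)Cc1cc(Br)c(O)c(Br)c1
A4 | alternative 2 | N,N'-di-Boc-tribromopiperazinomycin | Oc1c(Br)cc2cc1Oc1c(Br)cc(cc1Br)C[C@H]1CN(C(=O)OC(C)(C)C)[C@H](CN1C(=O)OC(C)(C)C)C2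
A5 | alternative 3 | bis-Cbz bis-aldehyde of the isodityrosine type (both α-carbons S) | O=C[C@H](Cc1ccc(Oc2cc(C[C@@H](C=O)NC(=O)OCc3ccccc3)ccc2O)cc1)NC(=O)OCc1ccccc1
A6 | alternative 3 | piperazinomycin | Oc1ccc2cc1Oc1ccc(cc1)C[C@H]1CN[C@H](CN1)C2
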